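The catechol unit of ring B, the chromene oxygen O1 and the neighbouring 8-hydroxyl, is the feature on which everything rests. As an acetonide, this unit already holds O1, C2 and both methyl groups. Lewis-acid opening turns the ketal into an aryl oxocarbenium ion, which takes up ethyl vinyl ether in a formal [4+2] (oxa-Povarov) annulation and loses ethanol: the C2–C3 and C4–C4a bonds of the pyran ring form and the 8-hydroxyl is set free in one operation. A bromine para to O1 steers the opening and then carries a palladium-catalysed carbonylative annulation with a prenylated phloroacetophenone that builds ring C of the flavone; removal of three MOM groups finishes.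

Key step: step 2

Remark: the target has no stereocentre; the only stereocentre on the route (C4 of intermediate 5) is racemic and is removed within the same step. Chromene numbering is O1, C2, C3, C4, C4a, C5 to C8, C8a.

Step 1
Reactants: 1 4-bromocatechol; 2 2,2-dimethoxypropane
Product: 3 5-bromo-2,2-dimethyl-1,3-benzodioxole
Conditions: TsOH·H2O (cat.), benzene, reflux, Soxhlet with 4 Å molecular sieves
Reagents that add atoms: none
Why: Acid-catalysed transketalisation of the catechol with the dimethyl ketal, driven by removal of methanol, should give the five-membered cyclic ketal.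

Step 2
Reactants: 3 5-bromo-2,2-dimethyl-1,3-benzodioxole; 4 ethyl vinyl ether
Product: 6 6-bromo-2,2-dimethyl-2H-chromen-8-ol, via 4-ethoxychroman adduct 5 (not isolated)
Conditions: TMSOTf (20 mol%), CH2Cl2, −40 °C, 4 (1.5 equiv) added over 2 h, then rt
Reagents that add atoms: none
Why: Proposed new method: TMSOTf should ionise the ketal at the C–O bond of the oxygen meta to bromine, leaving the aryl oxocarbenium ion ArO+=CMe2 (a cationic 2-oxadiene) on the oxygen para to bromine; ethyl vinyl ether adds through its CH2 terminus to the ketal carbon (C3–C2 bond), the new ethoxycarbenium ion alkylates the ring carbon ortho to that oxygen (C4–C4a bond), and the acid released eliminates ethanol from 5 to the chromene. The closest known reaction types are the oxa-Povarov reaction (aryl oxocarbenium ion plus alkene to a chroman, a formal [4+2] cycloaddition) and the Lewis-acid acetal–vinyl ether condensation; untested is the cyclic catechol ketal as the oxadiene source, which makes the ketal carbon C2 of the pyran and turns the departing oxygen into the free 8-hydroxyl. The pyran ring closes by intramolecular Friedel–Crafts alkylation, six-membered and exo with respect to the C=O+ bond, at the only free position ortho to the tethering oxygen. The stereocentre at C4 of 5 forms without control (racemic) and is erased by the elimination. The step needs regioselective ketal opening, which the bromine should secure because it is a resonance donor para to the oxygen that keeps the cationic carbon and only an inductive acceptor meta to the oxygen that leaves. It also needs ring closure to outrun a second vinyl ether addition, which slow addition of 4 at low temperature should secure.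

Step 3
Reactants: 6 6-bromo-2,2-dimethyl-2H-chromen-8-ol
Product: 7 6-bromo-8-(methoxymethoxy)-2,2-dimethyl-2H-chromene
Conditions: NaH, MOMCl, THF, 0 °C to rt
Reagents that add atoms: chloromethyl methyl ether, COCCl
Why: Williamson ether synthesis: the sodium phenoxide of 6 is alkylated on oxygen by chloromethyl methyl ether, and the aryl bromide and the chromene double bond are inert to NaH.

Step 4
Reactants: 8 1-(2,4,6-trihydroxyphenyl)ethanone (phloroacetophenone); 9 1-bromo-3-methylbut-2-ene (prenyl bromide)
Product: 10 1-[2,4,6-trihydroxy-3-(3-methylbut-2-en-1-yl)phenyl]ethanone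
Conditions: KOH (10% aq.), 9 (1.0 equiv), 0 °C to rt
Reagents that add atoms: none
Why: Direct C-alkylation (SN2 on carbon) of the ambident phloroglucinol-type phenoxide, favoured in water where the oxygens are hydrogen-bonded, should give the mono-C-prenyl compound, the two free ring positions being equivalent and over-alkylation limited by the stoichiometry.

Step 5
Reactants: 10 1-[2,4,6-trihydroxy-3-(3-methylbut-2-en-1-yl)phenyl]ethanone
Product: 11 1-[2-hydroxy-4,6-bis(methoxymethoxy)-3-(3-methylbut-2-en-1-yl)phenyl]ethanone
Conditions: MOMCl (2.2 equiv), K2CO3, acetone, 0 °C to rt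
Reagents that add atoms: chloromethyl methyl ether, COCCl
Why: Williamson ether synthesis under mild base: the 4-hydroxyl (most acidic, not hydrogen-bonded) and the unhindered 6-hydroxyl should react, whereas the 2-hydroxyl, wedged between the prenyl and acetyl groups and hydrogen-bonded to the carbonyl, should stay free, which fixes the later ring closure next to the prenyl group.

Step 6
Reactants: 7 6-bromo-8-(methoxymethoxy)-2,2-dimethyl-2H-chromene; 11 1-[2-hydroxy-4,6-bis(methoxymethoxy)-3-(3-methylbut-2-en-1-yl)phenyl]ethanone
Product: 14 5,7-bis(methoxymethoxy)-2-[8-(methoxymethoxy)-2,2-dimethyl-2H-chromen-6-yl]-8-(3-methylbut-2-en-1-yl)-4H-chromen-4-one, via aryl ester 12 (not isolated), via 1,3-diketone 13 (not isolated)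
Conditions: Pd(OAc)2 (3 mol%), dppb (6 mol%), DBU (3 equiv), CO (10 bar), DMSO, 120 °C
Reagents that add atoms: carbon monoxide, [C-]#[O+]
Why: Palladium-catalysed carbonylative flavone synthesis: oxidative addition of aryl bromide 7 to zerovalent palladium and CO insertion give an aroylpalladium species that acylates the phenoxide of 11 to ester 12, DBU then brings about the Baker–Venkataraman O-to-C acyl shift to diketone 13, and cyclodehydration through the only free hydroxyl, the one next to the prenyl group, closes the pyranone so that the prenyl group ends at C8.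

Step 7
Reactants: 14 5,7-bis(methoxymethoxy)-2-[8-(methoxymethoxy)-2,2-dimethyl-2H-chromen-6-yl]-8-(3-methylbut-2-en-1-yl)-4H-chromen-4-one
Product: 15 5,7-dihydroxy-2-(8-hydroxy-2,2-dimethyl-2H-chromen-6-yl)-8-(3-methylbut-2-en-1-yl)-4H-chromen-4-one
Conditions: HCl (3 M in MeOH), THF, 45 °C
Reagents that add atoms: none
Why: Acid-catalysed solvolysis of the three MOM acetals in methanol (acetal exchange to dimethoxymethane) should free the 5- and 7-hydroxyls and the hydroxyl of ring B, the mild temperature sparing the prenyl and chromene double bonds, and any diketone 13 carried over would be closed to the same flavone.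

Compound list
1 | 4-bromocatechol (4-bromobenzene-1,2-diol) | Oc1ccc(Br)cc1O | starting material
2 | 2,2-dimethoxypropane | COC(C)(C)OC | starting material
3 | 5-bromo-2,2-dimethyl-1,3-benzodioxole | CC1(C)Oc2ccc(Br)cc2O1 | intermediate
4 | ethyl vinyl ether | CCOC=C | starting material
5 | 6-bromo-4-ethoxy-2,2-dimethylchroman-8-ol (racemic, not isolated) | CCOC1CC(C)(C)Oc2c(O)cc(Br)cc12 | intermediate
6 | 6-bromo-2,2-dimethyl-2H-chromen-8-ol | CC1(C)C=Cc2cc(Br)cc(O)c2O1 | intermediate
7 | 6-bromo-8-(methoxymethoxy)-2,2-dimethyl-2H-chromene | COCOc1cc(Br)cc2C=CC(C)(C)Oc12 | intermediate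
8 | 1-(2,4,6-trihydroxyphenyl)ethanone (phloroacetophenone) | CC(=O)c1c(O)cc(O)cc1O | starting material
9 | 1-bromo-3-methylbut-2-ene (prenyl bromide) | CC(C)=CCBr | starting material
10 | 1-[2,4,6-trihydroxy-3-(3-methylbut-2-en-1-yl)phenyl]ethanone | CC(=O)c1c(O)cc(O)c(CC=C(C)C)c1O | intermediate
11 | 1-[2-hydroxy-4,6-bis(methoxymethoxy)-3-(3-methylbut-2-en-1-yl)phenyl]ethanone | CC(=O)c1c(OCOC)cc(OCOC)c(CC=C(C)C)c1O | intermediate
12 | 2-acetyl-3,5-bis(methoxymethoxy)-6-(3-methylbut-2-en-1-yl)phenyl 8-(methoxymethoxy)-2,2-dimethyl-2H-chromene-6-carboxylate (not isolated) | CC(=O)c1c(OCOC)cc(OCOC)c(CC=C(C)C)c1OC(=O)c1cc(OCOC)c2OC(C)(C)C=Cc2c1 | intermediate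
13 | 1-[2-hydroxy-4,6-bis(methoxymethoxy)-3-(3-methylbut-2-en-1-yl)phenyl]-3-[8-(methoxymethoxy)-2,2-dimethyl-2H-chromen-6-yl]propane-1,3-dione (not isolated) | COCOc1cc(OCOC)c(C(=O)CC(=O)c2cc(OCOC)c3OC(C)(C)C=Cc3c2)c(O)c1CC=C(C)C | intermediate
14 | 5,7-bis(methoxymethoxy)-2-[8-(methoxymethoxy)-2,2-dimethyl-2H-chromen-6-yl]-8-(3-methylbut-2-en-1-yl)-4H-chromen-4-one | CC(C)=CCc1c(OCOC)cc(OCOC)c2c(=O)cc(-c3cc(OCOC)c4OC(C)(C)C=Cc4c3)oc12 | intermediate
15 | 5,7-dihydroxy-2-(8-hydroxy-2,2-dimethyl-2H-chromen-6-yl)-8-(3-methylbut-2-en-1-yl)-4H-chromen-4-one | CC(C)=CCc1c(O)cc(O)c2c(=O)cc(-c3cc(O)c4c(c3)C=CC(C)(C)O4)oc12 | target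

Total step count: 7. Longest linear sequence: 5 steps (steps 1, 2, 3, 6 and 7).

Steps most likely to fail

1. Step 2 (bears the label "Proposed new method:").
   - What may go wrong: ionisation of the aryl ketal may be slower than acid-induced oligomerisation of the vinyl ether. The ketal may open at the other C–O bond, which would place the bromine at C5. The first adduct may add a second vinyl ether or rest as the seven-membered mixed acetal instead of closing onto the ring. The free phenol may be capped by excess vinyl ether.
   - Fallback (known chemistry, from 1 back to 7): NaH (1.0 equiv) and MOMCl (1.0 equiv) in DMF at 0 °C should alkylate the more acidic hydroxyl, the one meta to bromine, to give 4-bromo-2-(methoxymethoxy)phenol F1. This selectivity is expected to be modest, and the minor regioisomer is removed by chromatography.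
   - 3-Chloro-3-methylbut-1-yne, K2CO3, KI and CuI (cat.) in refluxing acetone should then give 4-bromo-2-(methoxymethoxy)-1-[(2-methylbut-3-yn-2-yl)oxy]benzene F2.
   - Heating F2 in N,N-diethylaniline at 190 °C (aromatic propargyl Claisen rearrangement, 1,5-hydrogen shift, oxa-6π electrocyclisation) should close the pyran at the only free ortho position and deliver 7 directly, where the route is rejoined.

2. Step 6.
   - What may go wrong: oxidative addition of the electron-rich bromide may be slow, or hydrodebromination may compete. Acyl transfer to the hindered, hydrogen-bonded phenoxide may be incomplete. The cascade may stall at the ester or the diketone.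
   - Fallback (stepwise classical sequence, from 7 back to 12): nBuLi in THF at −78 °C followed by CO2 and acidic work-up should give 8-(methoxymethoxy)-2,2-dimethyl-2H-chromene-6-carboxylic acid F3.
   - EDC·HCl and DMAP in CH2Cl2 with phenol 11 should give ester 12, now isolated.
   - KOH in pyridine at 50 °C (Baker–Venkataraman rearrangement) should give diketone 13. Taken into the conditions of step 7, 13 should undergo cyclodehydration and loss of the MOM groups in one operation to give 15.

3. Step 5.
   - What may go wrong: the second etherification may lose regiocontrol and alkylate the hydroxyl next to the prenyl group. The later ring closure would then take place away from the prenyl group.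
   - Fallback (the ortho oxygens are told apart by construction, from 8 back to 11): MOMCl (1.0 equiv) and iPr2NEt in CH2Cl2 at 0 °C should protect only the para hydroxyl and give 1-[2,6-dihydroxy-4-(methoxymethoxy)phenyl]ethanone F4.
   - Prenyl bromide 9 (1.0 equiv) and K2CO3 in acetone should etherify one of the two equivalent ortho hydroxyls to give 1-[2-hydroxy-4-(methoxymethoxy)-6-(3-methylbut-2-en-1-yloxy)phenyl]ethanone F5.
   - TBSCl and imidazole in DMF should give 1-[2-(tert-butyldimethylsilyloxy)-4-(methoxymethoxy)-6-(3-methylbut-2-en-1-yloxy)phenyl]ethanone F6.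
   - Heating in N,N-diethylaniline at 190 °C (Claisen rearrangement to the free ortho carbon, then Cope shift to the para carbon) should move the prenyl group to the carbon between the silyloxy and MOM-oxy groups and give 1-[2-(tert-butyldimethylsilyloxy)-6-hydroxy-4-(methoxymethoxy)-3-(3-methylbut-2-en-1-yl)phenyl]ethanone F7.
   - MOMCl and iPr2NEt should give 1-[2-(tert-butyldimethylsilyloxy)-4,6-bis(methoxymethoxy)-3-(3-methylbut-2-en-1-yl)phenyl]ethanone F8.
   - TBAF in THF at 0 °C should free the hydroxyl next to the prenyl group and give 11, where the route is rejoined.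

Further compounds
F1 | step 2 | 4-bromo-2-(methoxymethoxy)phenol | COCOc1cc(Br)ccc1O
F2 | step 2 | 4-bromo-2-(methoxymethoxy)-1-[(2-methylbut-3-yn-2-yl)oxy]benzene | COCOc1cc(Br)ccc1OC(C)(C)C#C
F3 | step 6 | 8-(methoxymethoxy)-2,2-dimethyl-2H-chromene-6-carboxylic acid | COCOc1cc(C(=O)O)cc2C=CC(C)(C)Oc12
F4 | step 5 | 1-[2,6-dihydroxy-4-(methoxymethoxy)phenyl]ethanone | CC(=O)c1c(O)cc(OCOC)cc1O
F5 | step 5 | 1-[2-hydroxy-4-(methoxymethoxy)-6-(3-methylbut-2-en-1-yloxy)phenyl]ethanone | CC(=O)c1c(O)cc(OCOC)cc1OCC=C(C)C
F6 | step 5 | 1-[2-(tert-butyldimethylsilyloxy)-4-(methoxymethoxy)-6-(3-methylbut-2-en-1-yloxy)phenyl]ethanone | CC(=O)c1c(O[Si](C)(C)C(C)(C)C)cc(OCOC)cc1OCC=C(C)C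
F7 | step 5 | 1-[2-(tert-butyldimethylsilyloxy)-6-hydroxy-4-(methoxymethoxy)-3-(3-methylbut-2-en-1-yl)phenyl]ethanone | CC(=O)c1c(O)cc(OCOC)c(CC=C(C)C)c1O[Si](C)(C)C(C)(C)C
F8 | step 5 | 1-[2-(tert-butyldimethylsilyloxy)-4,6-bis(methoxymethoxy)-3-(3-methylbut-2-en-1-yl)phenyl]ethanone | CC(=O)c1c(OCOC)cc(OCOC)c(CC=C(C)C)c1O[Si](C)(C)C(C)(C)C
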